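Retrosynthesis (labdane numbering throughout): the C18–O angeloyl bond and the C15 acid level go first. The C8 hydroxyl is traced back to a C7=C8 alkene and a carbonyl is added at C1. Ring B is then cut at C5–C6 and C9–C10 in one operation.
Enabling feature: ring B (C5–C10) shares the trans C5(H)–C10(CH3) edge with ring A, has nothing on C6, a methyl on C8 and the C11–C16 chain on C9. Its C7=C8 alkene form is therefore the formal [4+2] adduct of an (E)-3-methyl-1,3-diene across the C5=C10 bond of a ring-A 2-methylcyclohex-2-enone (C1=O).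
Forward order: ring A is made first by an enantioselective Diels–Alder reaction of methacrolein with an amino-siloxy diene, followed by α-methylation. The diene chain comes from (S)-citronellol by cross-metathesis and methylenation. Irradiation joins the two pieces and closes ring B; then C1 is deoxygenated, C7=C8 hydrated, C18 angeloylated and C15 oxidised.
Stereochemistry: C4 comes from the chiral diol catalyst and C13 from (S)-citronellol. C5, C10 and C9 are set in the photochemical step by relay from C4 and from the E geometry of the diene. C8 is set by oxygen delivery anti to the axial C10 methyl, and the Z alkene comes from angelic acid.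
Key step: step 9

Assumption: the (R,R)-diol of step 1 is taken to deliver the (S)-configured C4; if its sense is the opposite, the equally available (S,S)-diol is used and nothing else changes.

Step 1
Reactants: 1 methacrolein; 2 (E)-1-(dimethylamino)-3-(tert-butyldimethylsilyloxy)buta-1,3-diene
Product: 4 [4-(tert-butyldimethylsilyloxy)-2-(dimethylamino)-1-methylcyclohex-3-en-1-yl]methanol (NMe2 cis to CH2OH; quaternary carbon as C4 of 27), via cycloadduct aldehyde 3 (not isolated)
Conditions: (4R,5R)-2,2-dimethyl-α,α,α′,α′-tetra(1-naphthyl)-1,3-dioxolane-4,5-dimethanol (20 mol %), toluene, −80 °C; then LiAlH4, Et2O, −80 °C to rt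
Reagents that add atoms: none
Why: Hydrogen-bond-catalysed enantioselective Diels–Alder reaction in which the diol binds the aldehyde oxygen and shields one face of methacrolein, the amino-siloxy diene fixes the regiochemistry (the C–N carbon bonds the quaternary carbon) and the endo mode, so that C4 is set by the catalyst, and hydride reduction in the same flask secures the labile aldehyde.

Step 2
Reactants: 4 amino alcohol
Product: 6 (S)-4-(hydroxymethyl)-4-methylcyclohex-2-en-1-one, via amino ketone 5 (not isolated)
Conditions: HF (5% in MeCN/H2O), 0 °C to rt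
Reagents that add atoms: none
Why: Cleavage of the silyl enol ether followed by E1cB loss of dimethylamine is the standard unmasking of such cycloadducts; the C–N stereocentre vanishes and the quaternary C4 cannot epimerise.

Step 3
Reactants: 6 (S)-4-(hydroxymethyl)-4-methylcyclohex-2-en-1-one
Product: 7 (S)-4-[(tert-butyldimethylsilyloxy)methyl]-4-methylcyclohex-2-en-1-one
Conditions: TBSCl, imidazole, DMF, rt
Reagents that add atoms: TBSCl, CC(C)(C)[Si](C)(C)Cl
Why: Routine silylation of a primary alcohol; the TBS group makes the C18 arm clearly larger than the C4 methyl and can later be removed beside a TBDPS ether.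

Step 4
Reactants: 7 silyl ether enone
Product: 8 (S)-4-[(tert-butyldimethylsilyloxy)methyl]-2-iodo-4-methylcyclohex-2-en-1-one
Conditions: I2, pyridine/CH2Cl2 (1:1), 0 °C to rt
Reagents that add atoms: iodine, II
Why: α-Iodination of an enone by addition–elimination (pyridine adds at C5, the enolate is iodinated, pyridine leaves), a reaction well established for 4,4-disubstituted cyclohexenones.

Step 5
Reactants: 8 α-iodoenone
Product: 9 (S)-4-[(tert-butyldimethylsilyloxy)methyl]-2,4-dimethylcyclohex-2-en-1-one
Conditions: SnMe4, Pd2(dba)3 (cat.), AsPh3, CuI (cat.), NMP, 60 °C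
Reagents that add atoms: tetramethylstannane, C[Sn](C)(C)C
Why: Stille cross-coupling of an α-iodoenone, the usual way to place the C20 methyl on the α-carbon without touching ketone, silyl ether or C4.

Step 6
Reactants: 10 (S)-citronellol
Product: 11 (S)-citronellyl tert-butyldiphenylsilyl ether
Conditions: TBDPSCl, imidazole, DMF, rt
Reagents that add atoms: TBDPSCl, CC(C)(C)[Si](Cl)(c1ccccc1)c1ccccc1
Why: Routine silylation; TBDPS outlasts every later step up to the fluoride treatment of step 16, including the HF·pyridine of step 14.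

Step 7
Reactants: 11 (S)-citronellyl TBDPS ether; 1 methacrolein
Product: 12 (S,E)-8-(tert-butyldiphenylsilyloxy)-2,6-dimethyloct-2-enal
Conditions: 1 (5 equiv), second-generation Hoveyda–Grubbs catalyst (5 mol %), CH2Cl2, 40 °C
Reagents that add atoms: none
Why: Olefin cross-metathesis of a prenyl-type trisubstituted alkene with methacrolein, documented for citronellyl substrates, is driven by loss of isobutene and gives the thermodynamically preferred E enal, which fixes the C8=C9 geometry.

Step 8
Reactants: 12 (S,E)-enal
Product: 13 (S,E)-tert-butyl[(3,7-dimethylnona-6,8-dien-1-yl)oxy]diphenylsilane (C6H2=C7H–C8(CH3)=C9H–C11…C15–OTBDPS)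
Conditions: Ph3PCH3Br, KOt-Bu, THF, 0 °C
Reagents that add atoms: methyltriphenylphosphonium bromide, C[P+](c1ccccc1)(c1ccccc1)c1ccccc1.[Br-]
Why: Wittig methylenation of an enal adds C6 and leaves the E trisubstituted alkene and C13 untouched.

Step 9
Reactants: 9 (S)-4-[(tert-butyldimethylsilyloxy)methyl]-2,4-dimethylcyclohex-2-en-1-one; 13 (S,E)-3-methyl-1,3-diene with the C11–C15 chain
Product: 15 18-(tert-butyldimethylsilyloxy)-15-(tert-butyldiphenylsilyloxy)-ent-labd-7-en-1-one (trans-decalin; H5 anti to C20; C11 chain cis to C20; C4 C5 C9 C10 C13 as in 27), via triplet biradical 14 (not isolated)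
Conditions: hν (366 nm LED, Pyrex), 13 (4 equiv, ca. 1.5 M), degassed hexane/CH2Cl2, 0 °C
Reagents that add atoms: none
Why: Proposed new method: light of 366 nm is absorbed only by enone 9, whose twisted ππ* triplet bonds through C5 to the unsubstituted terminus C6 of s-cis 13 and gives triplet biradical 14 (tertiary α-keto radical at C10 plus a C7–C8–C9 allyl radical), which after spin inversion couples C9 with C10. The nearest established reaction type is the interception by 1,3-dienes of strained trans-cyclohept-2-enones and trans-cyclooct-2-enones made by irradiation, a thermal [4+2] step that leaves a trans ring fusion; cyclohex-2-enones are so far known to give trans-fused rings only in [2+2] photocycloadditions that run through the same kind of biradical. Ring B closes as a stepwise formal [4+2] cycloaddition whose second bond is a six-membered endo radical coupling at the allyl terminus C9, in competition with four-membered closure at C7. C5 is controlled by C4, because C6 enters in the ring plane of the twisted enone trans to the CH2OTBS group and ends equatorial with H5 axial; C10 is controlled by the axial C4 methyl, which lies 1,3-syn to the C10 lobe anti to H5 and leaves only the H5 side open, so that the small C20 methyl turns axial (trans fusion); C9 is controlled by the E geometry of the allyl terminus, which in the half-chair closure open to a C6-equatorial biradical holds the C11 chain pseudo-equatorial and thus cis to C20. The step needs capture of the triplet before energy transfer, [4+2] over [2+2], trans over cis fusion, one face at C5 and one epimer at C9: the high diene concentration serves the first, the C8 methyl (larger s-cis share, cisoid allyl radical) the second, the C4 quaternary centre the third and fourth, and mismatched biradicals can fall back to 9 and 13. The C9 outcome is the least secured, since a concerted carbonyl-endo addition to a fully formed trans-enone would place the chain trans to C20; the adduct ketone itself is transparent at 366 nm and so escapes Norrish α-cleavage.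

Step 10
Reactants: 15 ent-labd-7-en-1-one bis-silyl ether
Product: 16 the corresponding C1 alcohol (OH equatorial, cis to C20)
Conditions: LiAlH4, Et2O, 0 °C
Reagents that add atoms: none
Why: Hydride reduction of a ketone next to a quaternary carbon by axial attack from the face opposite the C20 methyl; the new carbinol centre is deleted in step 12, so its configuration has no consequence.

Step 11
Reactants: 16 C1 alcohol
Product: 17 O-(C1) S-methyl xanthate of 16
Conditions: NaH, THF, 0 °C to rt; CS2; MeI
Reagents that add atoms: carbon disulfide, S=C=S; iodomethane, CI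
Why: Xanthate formation (first half of the Barton–McCombie deoxygenation) uses small reagents that reach the hindered alkoxide, and no other free hydroxyl is present.

Step 12
Reactants: 17 xanthate
Product: 18 18-(tert-butyldimethylsilyloxy)-15-(tert-butyldiphenylsilyloxy)-ent-labd-7-ene
Conditions: Bu3SnH, AIBN (cat.), toluene, 110 °C
Reagents that add atoms: none
Why: Barton–McCombie radical deoxygenation; the secondary C1 radical has only disfavoured 4-exo or 5-endo paths to the C7=C8 alkene and is reduced by the stannane without touching any stereocentre.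

Step 13
Reactants: 18 ent-labd-7-ene bis-silyl ether
Product: 20 C8 tertiary alcohol (8-OH equatorial and anti to C20; C17 methyl axial; C8 as in 27), via C8 hydroperoxide 19 (not isolated)
Conditions: Mn(dpm)3 (dpm = dipivaloylmethanate, cat.), PhSiH3, O2 (1 atm), i-PrOH/CH2Cl2, 0 °C; then PPh3
Reagents that add atoms: dioxygen, O=O
Why: Mukaiyama hydration, in which hydrogen-atom transfer to C7 gives the tertiary C8 radical (Markovnikov) and O2 enters along the equatorial direction because the axial approach is blocked 1,3 by the C20 methyl; PPh3 then reduces the hydroperoxide.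

Step 14
Reactants: 20 tertiary alcohol bis-silyl ether
Product: 21 15-(tert-butyldiphenylsilyloxy)-ent-labdane-8,18-diol
Conditions: HF·pyridine, pyridine, THF, 0 °C to rt
Reagents that add atoms: none
Why: Selective desilylation, because buffered HF·pyridine cleaves an alkyl TBS ether far faster than a TBDPS ether and is too mild to ionise the tertiary alcohol.

Step 15
Reactants: 21 8,18-diol; 22 angelic acid [(Z)-2-methylbut-2-enoic acid]
Product: 24 C18 angelate of 21, via mixed anhydride 23 (not isolated)
Conditions: 2,4,6-Cl3C6H2COCl, Et3N, toluene, rt; then 21, 80 °C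
Reagents that add atoms: 2,4,6-trichlorobenzoyl chloride, O=C(Cl)c1c(Cl)cc(Cl)cc1Cl (its aroyl group is held only by 23)
Why: Yamaguchi-type mixed-anhydride esterification run without a nucleophilic catalyst, the known way to transfer an angeloyl group without Z to E isomerisation; only the primary C18 hydroxyl reacts, the tertiary C8 hydroxyl being too hindered.

Step 16
Reactants: 24 C18 angelate TBDPS ether
Product: 25 18-angeloyloxy-ent-labdane-8,15-diol
Conditions: TBAF, AcOH, THF, rt
Reagents that add atoms: none
Why: Fluoride desilylation buffered with acetic acid, so that the angelate is neither hydrolysed nor isomerised.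

Step 17
Reactants: 25 8,15-diol angelate
Product: 27 CNP0315745.1 (18-angeloyloxy-8-hydroxy-ent-labdan-15-oic acid; 4S 5S 8S 9S 10R 13S), via C15 aldehyde 26 (not isolated)
Conditions: TEMPO (cat.), PhI(OAc)2, MeCN/pH 7 buffer, rt
Reagents that add atoms: water, O
Why: Oxoammonium (TEMPO/PhI(OAc)2) oxidation of the only primary alcohol through the aldehyde hydrate to the acid; the tertiary alcohol and the electron-poor angelate alkene are inert.

Compound list
1 | methacrolein | C=C(C)C=O | starting material
2 | (E)-1-(dimethylamino)-3-(tert-butyldimethylsilyloxy)buta-1,3-diene | CN(C)/C=C/C(=C)O[Si](C)(C)C(C)(C)C | starting material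
3 | endo cycloadduct aldehyde (NMe2 cis to CHO) | O=C[C@@]1(C)CCC(O[Si](C)(C)C(C)(C)C)=C[C@H]1N(C)C | intermediate
4 | amino alcohol from reduction of 3 | OC[C@@]1(C)CCC(O[Si](C)(C)C(C)(C)C)=C[C@H]1N(C)C | intermediate
5 | β-(dimethylamino) ketone | OC[C@@]1(C)CCC(=O)C[C@H]1N(C)C | intermediate
6 | (S)-4-(hydroxymethyl)-4-methylcyclohex-2-en-1-one | OC[C@@]1(C)CCC(=O)C=C1 | intermediate
7 | (S)-4-[(tert-butyldimethylsilyloxy)methyl]-4-methylcyclohex-2-en-1-one | CC(C)(C)[Si](C)(C)OC[C@@]1(C)CCC(=O)C=C1 | intermediate
8 | (S)-4-[(tert-butyldimethylsilyloxy)methyl]-2-iodo-4-methylcyclohex-2-en-1-one | CC(C)(C)[Si](C)(C)OC[C@@]1(C)CCC(=O)C(I)=C1 | intermediate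
9 | (S)-4-[(tert-butyldimethylsilyloxy)methyl]-2,4-dimethylcyclohex-2-en-1-one | CC(C)(C)[Si](C)(C)OC[C@@]1(C)CCC(=O)C(C)=C1 | intermediate
10 | (S)-citronellol | CC(C)=CCC[C@H](C)CCO | starting material
11 | (S)-citronellyl TBDPS ether | CC(C)=CCC[C@H](C)CCO[Si](c1ccccc1)(c1ccccc1)C(C)(C)C | intermediate
12 | (S,E)-8-(tert-butyldiphenylsilyloxy)-2,6-dimethyloct-2-enal | O=C/C(C)=C/CC[C@H](C)CCO[Si](c1ccccc1)(c1ccccc1)C(C)(C)C | intermediate
13 | (S,E)-tert-butyl[(3,7-dimethylnona-6,8-dien-1-yl)oxy]diphenylsilane | C=C/C(C)=C/CC[C@H](C)CCO[Si](c1ccccc1)(c1ccccc1)C(C)(C)C | intermediate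
14 | triplet biradical (C5–C6 formed; radicals at C10 and on the cisoid C7–C9 allyl unit, drawn at C9) | CC(C)(C)[Si](C)(C)OC[C@@]1(C)CCC(=O)[C](C)[C@@H]1C/C=C(C)\[CH]CC[C@H](C)CCO[Si](c1ccccc1)(c1ccccc1)C(C)(C)C | intermediate
15 | 18-(TBS-oxy)-15-(TBDPS-oxy)-ent-labd-7-en-1-one | CC(C)(C)[Si](C)(C)OC[C@@]1(C)CCC(=O)[C@]2(C)[C@@H]1CC=C(C)[C@H]2CC[C@H](C)CCO[Si](c1ccccc1)(c1ccccc1)C(C)(C)C | intermediate
16 | C1 alcohol (OH equatorial, cis to C20) | CC(C)(C)[Si](C)(C)OC[C@@]1(C)CC[C@H](O)[C@]2(C)[C@@H]1CC=C(C)[C@H]2CC[C@H](C)CCO[Si](c1ccccc1)(c1ccccc1)C(C)(C)C | intermediate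
17 | C1 S-methyl xanthate | CC(C)(C)[Si](C)(C)OC[C@@]1(C)CC[C@H](OC(=S)SC)[C@]2(C)[C@@H]1CC=C(C)[C@H]2CC[C@H](C)CCO[Si](c1ccccc1)(c1ccccc1)C(C)(C)C | intermediate
18 | 18-(TBS-oxy)-15-(TBDPS-oxy)-ent-labd-7-ene | CC(C)(C)[Si](C)(C)OC[C@@]1(C)CCC[C@]2(C)[C@@H]1CC=C(C)[C@H]2CC[C@H](C)CCO[Si](c1ccccc1)(c1ccccc1)C(C)(C)C | intermediate
19 | C8 hydroperoxide | CC(C)(C)[Si](C)(C)OC[C@@]1(C)CCC[C@]2(C)[C@@H]1CC[C@](C)(OO)[C@H]2CC[C@H](C)CCO[Si](c1ccccc1)(c1ccccc1)C(C)(C)C | intermediate
20 | C8 tertiary alcohol bis-silyl ether | CC(C)(C)[Si](C)(C)OC[C@@]1(C)CCC[C@]2(C)[C@@H]1CC[C@](C)(O)[C@H]2CC[C@H](C)CCO[Si](c1ccccc1)(c1ccccc1)C(C)(C)C | intermediate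
21 | 15-(TBDPS-oxy)-ent-labdane-8,18-diol | OC[C@@]1(C)CCC[C@]2(C)[C@@H]1CC[C@](C)(O)[C@H]2CC[C@H](C)CCO[Si](c1ccccc1)(c1ccccc1)C(C)(C)C | intermediate
22 | angelic acid | C/C=C(/C)C(=O)O | starting material
23 | angelic 2,4,6-trichlorobenzoic anhydride | C/C=C(/C)C(=O)OC(=O)c1c(Cl)cc(Cl)cc1Cl | intermediate
24 | C18 angelate, C15 TBDPS ether | C/C=C(/C)C(=O)OC[C@@]1(C)CCC[C@]2(C)[C@@H]1CC[C@](C)(O)[C@H]2CC[C@H](C)CCO[Si](c1ccccc1)(c1ccccc1)C(C)(C)C | intermediate
25 | 18-angeloyloxy-ent-labdane-8,15-diol | C/C=C(/C)C(=O)OC[C@@]1(C)CCC[C@]2(C)[C@@H]1CC[C@](C)(O)[C@H]2CC[C@H](C)CCO | intermediate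
26 | C15 aldehyde | C/C=C(/C)C(=O)OC[C@@]1(C)CCC[C@]2(C)[C@@H]1CC[C@](C)(O)[C@H]2CC[C@H](C)CC=O | intermediate
27 | CNP0315745.1 | C/C=C(/C)C(=O)OC[C@@]1(C)CCC[C@]2(C)[C@@H]1CC[C@](C)(O)[C@H]2CC[C@H](C)CC(=O)O | target

Total step count: 17. Longest linear sequence: 14 steps (steps 1–5 and 9–17); steps 6–8 form the second branch.

Steps most likely to fail

1. Step 9 (new method).
What may go wrong:
- The enone triplet may pass its energy to the diene, which causes E/Z scrambling and diene dimerisation.
- The biradical may close at C7 to a vinylcyclobutane.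
- The biradical may close to the cis-fused ring.
- The chain may end up trans to C20.

The fallback sets out from 13 and 9 and comes back at 18. It uses known chemistry and makes the two ring-B bonds one after the other by polar reactions, which also makes steps 10–12 unnecessary. 9-BBN adds to the vinyl group of 13 to give the B-alkyl borane F1, which NaBO3 oxidises to the homoallylic alcohol F2 with the E alkene untouched. CBr4/PPh3 then gives the bromide F3, and magnesium gives the Grignard reagent F4. Conjugate addition of F4 to 9, catalysed by CuBr·SMe2, forms C5–C6 trans to the CH2OTBS group, and the regiodefined enolate is trapped with N-(5-chloro-2-pyridyl)triflimide as the enol triflate F5. Formate reduction (Pd(OAc)2, PPh3, HCO2H, Et3N, DMF) removes the C1 oxygen and leaves the C1=C10 alkene of the monocyclic diene F6. Brønsted-acid cyclisation (SnCl4-activated 2-methoxyphenol, CH2Cl2, −78 °C) protonates C1. The C10 cation is then captured by the E C8=C9 alkene through a chair-like transition state, the established closure of α-monocyclic terpenoid dienes to trans-decalins with an equatorial C9 chain. Proton loss from the C8 cation gives 18, and any exocyclic C8=C17 isomer is carried into the same alcohol 20 by step 13.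

2. Step 13.
What may go wrong:
- Facial selectivity may be poor when O2 captures the nearly planar C8 radical.
- Hydrogen-atom transfer to the hindered alkene may be slow.

The fallback sets out from 18 and comes back at 20. It replaces the radical hydration by a stereospecific two-electron sequence. mCPBA (NaHCO3, CH2Cl2, 0 °C) epoxidises the C7=C8 alkene from the face anti to the C20 methyl to give the epoxide F7. LiEt3BH (THF, reflux) then opens it at the less substituted C7, so the C8–O bond, and with it the configuration at C8, is kept.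

3. Step 15.
What may go wrong:
- The angeloyl group may isomerise from Z to E during the slow acylation of the neopentyl C18 hydroxyl.

The fallback sets out from 21 and comes back at 24. It builds the Z alkene on the ester instead of transferring it. 2-[Bis(2,2,2-trifluoroethoxy)phosphoryl]propanoic acid is coupled to the C18 hydroxyl (EDC, DMAP, CH2Cl2) to give the phosphonopropionate F8. A Still–Gennari olefination with acetaldehyde (KHMDS, 18-crown-6, THF, −78 °C) then gives the (Z)-2-methylbut-2-enoate 24.

Further compounds
F1 | step 9 | B-alkyl-9-borabicyclo[3.3.1]nonane from 13 | C1CC2CCCC(C1)B2CC/C(C)=C/CC[C@H](C)CCO[Si](c1ccccc1)(c1ccccc1)C(C)(C)C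
F2 | step 9 | (S,E)-9-(tert-butyldiphenylsilyloxy)-3,7-dimethylnon-3-en-1-ol | OCC/C(C)=C/CC[C@H](C)CCO[Si](c1ccccc1)(c1ccccc1)C(C)(C)C
F3 | step 9 | homoallylic bromide | BrCC/C(C)=C/CC[C@H](C)CCO[Si](c1ccccc1)(c1ccccc1)C(C)(C)C
F4 | step 9 | homoallylic Grignard reagent | Br[Mg]CC/C(C)=C/CC[C@H](C)CCO[Si](c1ccccc1)(c1ccccc1)C(C)(C)C
F5 | step 9 | C1 enol triflate with the C6–C15 chain on C5 (trans to CH2OTBS) | CC(C)(C)[Si](C)(C)OC[C@@]1(C)CCC(OS(=O)(=O)C(F)(F)F)=C(C)[C@@H]1CC/C(C)=C/CC[C@H](C)CCO[Si](c1ccccc1)(c1ccccc1)C(C)(C)C
F6 | step 9 | monocyclic diene (C1=C10 and E C8=C9) | CC(C)(C)[Si](C)(C)OC[C@@]1(C)CCC=C(C)[C@@H]1CC/C(C)=C/CC[C@H](C)CCO[Si](c1ccccc1)(c1ccccc1)C(C)(C)C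
F7 | step 13 | 7,8-epoxide anti to C20 | CC(C)(C)[Si](C)(C)OC[C@@]1(C)CCC[C@]2(C)[C@@H]1C[C@@H]3O[C@]3(C)[C@H]2CC[C@H](C)CCO[Si](c1ccccc1)(c1ccccc1)C(C)(C)C
F8 | step 15 | C18 2-[bis(2,2,2-trifluoroethoxy)phosphoryl]propanoate (both epimers at the phosphonate carbon) | CC(P(=O)(OCC(F)(F)F)OCC(F)(F)F)C(=O)OC[C@@]1(C)CCC[C@]2(C)[C@@H]1CC[C@](C)(O)[C@H]2CC[C@H](C)CCO[Si](c1ccccc1)(c1ccccc1)C(C)(C)C
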